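**Retrosynthetic overview**
1. The target is traced back to its 7-O-allyl ether and then to the C4 dithioketal: the 7-OH is freed last with zerovalent palladium, and the C4 ketone is released from a temporary 1,3-dithiane ring that is not in the target.
2. Ring C is disconnected at C3–C4 and O1–C8a in one operation: a lithiated 2-(2-fluoroaryl)-1,3-dithiane (ring A, C4 as masked acyl anion) plus an (R)-aryloxirane (ring B carrying O1, C2 and C3). Oxirane opening at C3 makes C3–C4 and frees the O1 alkoxide, which closes ring C by SNAr at C8a in the same pot.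
3. Enabling feature: in ring C, O1 (on C2) and C3 are vicinal, so O1–C2–C3 maps onto a terminal oxirane through a temporary O1–C3 bond. The C4 carbonyl sits on C4a, ortho to the O1-bearing C8a of ring A, so C4 can react as an acyl anion and C8a as an SNAr site.
4. The ring B oxirane comes from 3-bromo-4-hydroxybenzaldehyde: Claisen rearrangement and cross-metathesis (prenyl), Heck reaction (hydroxymethylbutenyl arm), Corey–Chaykovsky epoxidation and hydrolytic kinetic resolution (C2 stereocentre).
5. Ring order: rings A and B are bought as benzenes; the temporary oxirane (step 6) and dithiane (step 9) are made first; ring C is closed last (step 10); the dithiane is cleaved in step 11.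

Key step: step 10

Remark on the chemistry: the target is the (2S)-flavanone; C2 is carried in as an (R)-oxirane, and the descriptor changes only because C3 exchanges its oxygen for C4 in the CIP ranking (the spatial arrangement at C2 is kept).

**Route**

Step 1
Reactants: 1 3-bromo-4-hydroxybenzaldehyde; 2 allyl bromide
Product: 3 4-(allyloxy)-3-bromobenzaldehyde
Conditions: K2CO3, DMF, rt
Reagents that add atoms: allyl bromide, C=CCBr
Why: Williamson ether synthesis of an acidic para-formyl phenoxide with a primary allylic bromide should be clean.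

Step 2
Reactants: 3 4-(allyloxy)-3-bromobenzaldehyde
Product: 4 3-allyl-5-bromo-4-hydroxybenzaldehyde
Conditions: N,N-diethylaniline, 195 °C
Reagents that add atoms: none
Why: aromatic Claisen rearrangement ([3,3]-sigmatropic shift, then tautomerisation) can end productively only at the free ortho carbon, because the other ortho position carries bromine.

Step 3
Reactants: 4 3-allyl-5-bromo-4-hydroxybenzaldehyde; 5 iodomethane
Product: 6 3-allyl-5-bromo-4-methoxybenzaldehyde
Conditions: MeI, K2CO3, acetone, 50 °C
Reagents that add atoms: iodomethane, CI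
Why: Williamson O-methylation of the acidic, doubly ortho-substituted phenol should proceed without touching the aldehyde or the allyl group.

Step 4
Reactants: 6 3-allyl-5-bromo-4-methoxybenzaldehyde; 7 2-methylbut-2-ene
Product: 8 3-bromo-4-methoxy-5-(3-methylbut-2-en-1-yl)benzaldehyde
Conditions: second-generation Grubbs catalyst (H2IMes)(PCy3)Cl2Ru=CHPh (3 mol %), 2-methylbut-2-ene/CH2Cl2, 40 °C, sealed tube
Reagents that add atoms: 2-methylbut-2-ene, CC=C(C)C
Why: olefin cross-metathesis of a terminal allyl arene with excess 2-methylbut-2-ene is the standard allyl-to-prenyl conversion, and the trisubstituted product alkene, the aldehyde and the aryl bromide should be left alone.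

Step 5
Reactants: 8 3-bromo-4-methoxy-5-(3-methylbut-2-en-1-yl)benzaldehyde; 9 2-methylbut-3-en-2-ol
Product: 10 3-[(E)-3-hydroxy-3-methylbut-1-en-1-yl]-4-methoxy-5-(3-methylbut-2-en-1-yl)benzaldehyde
Conditions: Pd(OAc)2, P(o-tol)3, Et3N, DMF, 100 °C
Reagents that add atoms: 2-methylbut-3-en-2-ol, C=CC(C)(C)O
Why: Mizoroki–Heck reaction of the aryl bromide with a monosubstituted alkene that has no hydrogen on the carbinol carbon, so β-hydride elimination can only give the (E)-styrenyl tertiary alcohol, while the trisubstituted prenyl alkene does not insert.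

Step 6
Reactants: 10 3-[(E)-3-hydroxy-3-methylbut-1-en-1-yl]-4-methoxy-5-(3-methylbut-2-en-1-yl)benzaldehyde; 11 trimethylsulfonium iodide
Product: 13 racemic (E)-4-[2-methoxy-3-(3-methylbut-2-en-1-yl)-5-(oxiran-2-yl)phenyl]-2-methylbut-3-en-2-ol, via dimethylsulfonium methylide 12 (not isolated)
Conditions: Me3SI (2.5 equiv), n-BuLi (2.4 equiv), THF, −10 °C; then 10, −10 °C → rt
Reagents that add atoms: trimethylsulfonium iodide, C[S+](C)C.[I-]
Why: Corey–Chaykovsky methylene transfer to a non-enolisable aryl aldehyde should give the terminal oxirane as a racemate, the excess ylide covering the free tertiary alcohol and the DMSO-free conditions sparing the prenyl group.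

Step 7
Reactants: 13 racemic (E)-4-[2-methoxy-3-(3-methylbut-2-en-1-yl)-5-(oxiran-2-yl)phenyl]-2-methylbut-3-en-2-ol
Product: 14 (E)-4-{2-methoxy-3-(3-methylbut-2-en-1-yl)-5-[(2R)-oxiran-2-yl]phenyl}-2-methylbut-3-en-2-ol
Conditions: (R,R)-(salen)Co [N,N′-bis(3,5-di-tert-butylsalicylidene)-(1R,2R)-cyclohexane-1,2-diaminocobalt, divalent cobalt] (1 mol %), AcOH, air, giving (R,R)-(salen)Co(OAc) (trivalent cobalt); H2O (0.55 equiv), THF, 0 °C → rt
Reagents that add atoms: none
Why: Jacobsen hydrolytic kinetic resolution of a terminal aryl oxirane, in which the (R,R)-catalyst should hydrolyse the (S)-oxirane to the diol and leave the (R)-oxirane (at most half of 13), so the C2 configuration of the target is selected here by the catalyst and is to be confirmed (chiral HPLC, comparison with material from the fallback) before step 10.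

Step 8
Reactants: 15 2-fluoro-4-hydroxybenzaldehyde; 2 allyl bromide
Product: 16 4-(allyloxy)-2-fluorobenzaldehyde
Conditions: K2CO3, acetone, 50 °C
Reagents that add atoms: allyl bromide, C=CCBr
Why: Williamson ether synthesis installs a phenol protecting group that resists n-BuLi at low temperature and is later removed under neutral conditions.

Step 9
Reactants: 16 4-(allyloxy)-2-fluorobenzaldehyde; 17 propane-1,3-dithiol
Product: 18 2-[4-(allyloxy)-2-fluorophenyl]-1,3-dithiane
Conditions: BF3·OEt2 (cat.), CH2Cl2, 0 °C
Reagents that add atoms: propane-1,3-dithiol, SCCCS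
Why: Lewis-acid-catalysed dithioacetalisation of the aldehyde installs the temporary ring that turns the future C4 into an acyl anion equivalent (Corey–Seebach umpolung).

Step 10
Reactants: 18 2-[4-(allyloxy)-2-fluorophenyl]-1,3-dithiane; 14 (E)-4-{2-methoxy-3-(3-methylbut-2-en-1-yl)-5-[(2R)-oxiran-2-yl]phenyl}-2-methylbut-3-en-2-ol
Product: 21 (2S)-7-(allyloxy)-2-{3-[(E)-3-hydroxy-3-methylbut-1-en-1-yl]-4-methoxy-5-(3-methylbut-2-en-1-yl)phenyl}spiro[chromane-4,2′-[1,3]dithiane], via 2-lithio-1,3-dithiane 19 (not isolated), via open-chain dilithium alkoxide 20 (not isolated)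
Conditions: 18 (2.2 equiv), n-BuLi (2.1 equiv), THF, −78 → −30 °C; 14 (1 equiv), −30 °C → rt; then KOtBu (1.5 equiv), DMPU, 60 °C; aq. NH4Cl
Reagents that add atoms: none
Why: n-BuLi removes the acidic dithiane C–H of 18 to give 19; one equivalent of 19 is spent as base on the tertiary alcohol of 14 and the next opens the oxirane by SN2 attack at the unsubstituted carbon, which forms C3–C4 and releases O1 as alkoxide 20. After lithium–potassium exchange with KOtBu, this alkoxide adds to the fluorine-bearing C8a of ring A and expels fluoride (addition–elimination SNAr through a Meisenheimer adduct), closing ring C as a six-membered ring (formally 6-exo attack on the arene, helped by the gem-dithio substituent at C4). The closest known reactions are the alkylation of 2-aryl-2-lithio-1,3-dithianes with terminal aryl oxiranes and the alkoxide SNAr cyclisation of 3-(2-fluoroaryl)propan-1-ols to chromans, run here in one pot. No new stereocentre is formed: C2 comes from 14 and its C–O bond is never broken, so the (R)-oxirane should give the (2S)-chroman with retention. The step needs opening at CH2 and not at the benzylic carbon (secured by the bulky tertiary carbanion and by the 4-methoxy group of ring B, which is twisted out of conjugation by its two ortho substituents), and deprotonation of 18 at the dithiane carbon only (secured by its much higher acidity, n-BuLi being consumed before 14 is added). Because C4 stays masked, retro-aldol cleavage and ring opening by retro-oxa-Michael reaction cannot racemise C2 under the basic conditions.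

Step 11
Reactants: 21 (2S)-7-(allyloxy)-2-{3-[(E)-3-hydroxy-3-methylbut-1-en-1-yl]-4-methoxy-5-(3-methylbut-2-en-1-yl)phenyl}spiro[chromane-4,2′-[1,3]dithiane]
Product: 22 (2S)-7-(allyloxy)-2-{3-[(E)-3-hydroxy-3-methylbut-1-en-1-yl]-4-methoxy-5-(3-methylbut-2-en-1-yl)phenyl}chroman-4-one
Conditions: MeI, CaCO3, MeCN/H2O (4:1), 45 °C
Reagents that add atoms: water, O
Why: alkylative hydrolysis of the dithioketal (S-methylation, ionisation to a thionium ion stabilised by the ortho- and para-oxygenated ring A, capture by water) is buffered and non-oxidising, so the alkenes, the tertiary allylic alcohol and the C2 stereocentre should survive.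

Step 12
Reactants: 22 (2S)-7-(allyloxy)-2-{3-[(E)-3-hydroxy-3-methylbut-1-en-1-yl]-4-methoxy-5-(3-methylbut-2-en-1-yl)phenyl}chroman-4-one
Product: 23 (2S)-7-hydroxy-2-{3-[(E)-3-hydroxy-3-methylbut-1-en-1-yl]-4-methoxy-5-(3-methylbut-2-en-1-yl)phenyl}chroman-4-one (target)
Conditions: Pd(PPh3)4 (zerovalent palladium, 5 mol %), morpholine (2 equiv), THF, rt
Reagents that add atoms: none
Why: Tsuji–Trost deallylation, in which the para-acyl phenoxide is a good leaving group for π-allyl formation and morpholine traps the allyl unit, should free the 7-OH at room temperature without acid (tertiary allylic alcohol, prenyl) or strong base (C2 of the flavanone).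

**Compound list**
1 | 3-bromo-4-hydroxybenzaldehyde | O=Cc1ccc(O)c(Br)c1 | starting material
2 | allyl bromide | C=CCBr | starting material
3 | 4-(allyloxy)-3-bromobenzaldehyde | O=Cc1ccc(OCC=C)c(Br)c1 | intermediate
4 | 3-allyl-5-bromo-4-hydroxybenzaldehyde | O=Cc1cc(Br)c(O)c(CC=C)c1 | intermediate
5 | iodomethane | CI | starting material
6 | 3-allyl-5-bromo-4-methoxybenzaldehyde | COc1c(Br)cc(C=O)cc1CC=C | intermediate
7 | 2-methylbut-2-ene | CC=C(C)C | starting material
8 | 3-bromo-4-methoxy-5-(3-methylbut-2-en-1-yl)benzaldehyde | COc1c(Br)cc(C=O)cc1CC=C(C)C | intermediate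
9 | 2-methylbut-3-en-2-ol | C=CC(C)(C)O | starting material
10 | 3-[(E)-3-hydroxy-3-methylbut-1-en-1-yl]-4-methoxy-5-(3-methylbut-2-en-1-yl)benzaldehyde | COc1c(/C=C/C(C)(C)O)cc(C=O)cc1CC=C(C)C | intermediate
11 | trimethylsulfonium iodide | C[S+](C)C.[I-] | starting material
12 | dimethylsulfonium methylide | C[S+](C)[CH2-] | intermediate (not isolated)
13 | racemic (E)-4-[2-methoxy-3-(3-methylbut-2-en-1-yl)-5-(oxiran-2-yl)phenyl]-2-methylbut-3-en-2-ol | COc1c(/C=C/C(C)(C)O)cc(C2CO2)cc1CC=C(C)C | intermediate
14 | (E)-4-{2-methoxy-3-(3-methylbut-2-en-1-yl)-5-[(2R)-oxiran-2-yl]phenyl}-2-methylbut-3-en-2-ol | COc1c(/C=C/C(C)(C)O)cc([C@@H]2CO2)cc1CC=C(C)C | intermediate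
15 | 2-fluoro-4-hydroxybenzaldehyde | O=Cc1ccc(O)cc1F | starting material
16 | 4-(allyloxy)-2-fluorobenzaldehyde | O=Cc1ccc(OCC=C)cc1F | intermediate
17 | propane-1,3-dithiol | SCCCS | starting material
18 | 2-[4-(allyloxy)-2-fluorophenyl]-1,3-dithiane | C=CCOc1ccc(C2SCCCS2)c(F)c1 | intermediate
19 | 2-[4-(allyloxy)-2-fluorophenyl]-2-lithio-1,3-dithiane | [Li]C1(SCCCS1)c1ccc(OCC=C)cc1F | intermediate (not isolated)
20 | dilithium alkoxide of (E)-4-{5-[(1S)-2-{2-[4-(allyloxy)-2-fluorophenyl]-1,3-dithian-2-yl}-1-hydroxyethyl]-2-methoxy-3-(3-methylbut-2-en-1-yl)phenyl}-2-methylbut-3-en-2-ol | COc1c(/C=C/C(C)(C)O[Li])cc([C@@H](O[Li])CC2(SCCCS2)c2ccc(OCC=C)cc2F)cc1CC=C(C)C | intermediate (not isolated)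
21 | (2S)-7-(allyloxy)-2-{3-[(E)-3-hydroxy-3-methylbut-1-en-1-yl]-4-methoxy-5-(3-methylbut-2-en-1-yl)phenyl}spiro[chromane-4,2′-[1,3]dithiane] | COc1c(/C=C/C(C)(C)O)cc([C@@H]2CC3(SCCCS3)c3ccc(OCC=C)cc3O2)cc1CC=C(C)C | intermediate
22 | (2S)-7-(allyloxy)-2-{3-[(E)-3-hydroxy-3-methylbut-1-en-1-yl]-4-methoxy-5-(3-methylbut-2-en-1-yl)phenyl}chroman-4-one | COc1c(/C=C/C(C)(C)O)cc([C@@H]2CC(=O)c3ccc(OCC=C)cc3O2)cc1CC=C(C)C | intermediate
23 | (2S)-7-hydroxy-2-{3-[(E)-3-hydroxy-3-methylbut-1-en-1-yl]-4-methoxy-5-(3-methylbut-2-en-1-yl)phenyl}chroman-4-one | COc1c(/C=C/C(C)(C)O)cc([C@@H]2CC(=O)c3ccc(O)cc3O2)cc1CC=C(C)C | target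

**Step count**
Total: 12 steps. Longest linear sequence: 10 steps (steps 1–7, then 10–12); steps 8–9 form the second branch.

**Steps most likely to fail**

Step 10. Fluoride displacement from the unactivated ring A may be slow, and the potassium alkoxide medium needed to drive it may move the allyl ether or prenyl double bond into conjugation. Some opening of the oxirane at the benzylic carbon, or ring metalation of 18 between fluorine and oxygen, would also lower the return.
Fallback (sets out from 13, comes back at 21): the aryl–oxygen bond is bought in and ring C is closed at O1–C2 instead.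
- Racemic oxirane 13 is resolved with the enantiomeric (S,S)-(salen)Co(OAc) to leave the (S)-oxirane F1.
- Commercial 2,4-dihydroxybenzaldehyde is allylated at the more acidic 4-hydroxyl (allyl bromide, KHCO3, MeCN) to 4-(allyloxy)-2-hydroxybenzaldehyde F2.
- F2 is converted with propane-1,3-dithiol 17 and BF3·OEt2 into 2-[4-(allyloxy)-2-hydroxyphenyl]-1,3-dithiane F3.
- The dilithio derivative of F3 (n-BuLi in excess, THF, −30 °C) opens F1 at the CH2 carbon to the (1R)-configured phenol alcohol F4.
- A Mitsunobu etherification (PPh3, DIAD, THF, 0 °C) closes ring C with inversion at C2 and gives 21.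

Step 7. The cobalt Lewis acid may discriminate poorly between the enantiomers of this electron-rich aryl oxirane or isomerise it to the arylacetaldehyde, and half of the material is lost in any case.
Fallback (sets out from 10, comes back at 14): the stereocentre is set by asymmetric ketone reduction.
- Chloromethyllithium (ICH2Cl, MeLi·LiBr, THF, −78 °C, cold AcOH quench) adds to aldehyde 10 to give the racemic chlorohydrin F5.
- Dess–Martin periodinane with NaHCO3 oxidises it to the α-chloro ketone F6.
- Noyori transfer hydrogenation with RuCl[(S,S)-TsDPEN](p-cymene) in HCO2H/Et3N should give the (R)-chlorohydrin F7.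
- K2CO3 in MeOH closes F7 to 14 without touching the stereocentre.

Step 11. The alkylative hydrolysis may stall at the sulfonium stage, or acid that escapes the buffer may ionise the tertiary styrenyl alcohol.
Fallback (sets out from 21, comes back at 23): the last two operations are inverted and a thiophilic metal replaces the alkylating agent.
- Pd(PPh3)4 with morpholine removes the allyl group from 21 to give the free 7-phenol dithioketal F8, whose para-hydroxyl assists ionisation of the C4–S bonds.
- AgNO3 with 2,6-lutidine in aqueous THF should then hydrolyse the dithioketal to 23 directly.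

Further compounds
F1 | step 10 | (E)-4-{2-methoxy-3-(3-methylbut-2-en-1-yl)-5-[(2S)-oxiran-2-yl]phenyl}-2-methylbut-3-en-2-ol | COc1c(/C=C/C(C)(C)O)cc([C@H]2CO2)cc1CC=C(C)C
F2 | step 10 | 4-(allyloxy)-2-hydroxybenzaldehyde | O=Cc1ccc(OCC=C)cc1O
F3 | step 10 | 2-[4-(allyloxy)-2-hydroxyphenyl]-1,3-dithiane | C=CCOc1ccc(C2SCCCS2)c(O)c1
F4 | step 10 | (E)-4-{5-[(1R)-2-{2-[4-(allyloxy)-2-hydroxyphenyl]-1,3-dithian-2-yl}-1-hydroxyethyl]-2-methoxy-3-(3-methylbut-2-en-1-yl)phenyl}-2-methylbut-3-en-2-ol | COc1c(/C=C/C(C)(C)O)cc([C@H](O)CC2(SCCCS2)c2ccc(OCC=C)cc2O)cc1CC=C(C)C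
F5 | step 7 | racemic (E)-4-[5-(2-chloro-1-hydroxyethyl)-2-methoxy-3-(3-methylbut-2-en-1-yl)phenyl]-2-methylbut-3-en-2-ol | COc1c(/C=C/C(C)(C)O)cc(C(O)CCl)cc1CC=C(C)C
F6 | step 7 | 2-chloro-1-{3-[(E)-3-hydroxy-3-methylbut-1-en-1-yl]-4-methoxy-5-(3-methylbut-2-en-1-yl)phenyl}ethan-1-one | COc1c(/C=C/C(C)(C)O)cc(C(=O)CCl)cc1CC=C(C)C
F7 | step 7 | (E)-4-{5-[(1R)-2-chloro-1-hydroxyethyl]-2-methoxy-3-(3-methylbut-2-en-1-yl)phenyl}-2-methylbut-3-en-2-ol | COc1c(/C=C/C(C)(C)O)cc([C@@H](O)CCl)cc1CC=C(C)C
F8 | step 11 | (2S)-2-{3-[(E)-3-hydroxy-3-methylbut-1-en-1-yl]-4-methoxy-5-(3-methylbut-2-en-1-yl)phenyl}spiro[chromane-4,2′-[1,3]dithian]-7-ol | COc1c(/C=C/C(C)(C)O)cc([C@@H]2CC3(SCCCS3)c3ccc(O)cc3O2)cc1CC=C(C)C
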